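**Slow drain.** Start from the slowness of the spring run. Its single product falls almost in a straight line, from 61.9 % at 25.0 min to 44.3 % at 40.0 min. Read this as a pseudo-zero-order loss: crystals hold the dissolved single product at a steady level, so the pace follows c(reagent). At that pace, the whole charge would go in 85.2 min. Each single product took one reagent and each double product two, so c(reagent) stood near 1.22 M.

the same everywhere: starting material 0.60 M

| charge | reagent | remark | time |
|---|---|---|---|
| dusk | 0.27 M | run made earlier |  |
| spring | 2.1 M | run made earlier |  |
| Sunday's | 0.480 M |  | 80 min |
| Thursday's | 1.20 M |  | 80 min |
| Tuesday's | 2.40 M |  | 80 min |

| run | time / min | single product / % |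
|---|---|---|
| dusk | 4.00 | 13.6 |
| dusk | 10.0 | 23.5 |
| dusk | 20.0 | 33.1 |
| dusk | 30.0 | 36.2 |
| dusk | 40.0 | 38.8 |
| spring | 8.00 | 74.6 |
| spring | 15.0 | 73.5 |
| spring | 25.0 | 61.9 |
| spring | 30.0 | 55.9 |
| spring | 40.0 | 44.3 |

(standard deviation of a reading: 0.5 percentage points)

- amount of single product at the end, in percent of the starting material charged, for each flask in turn (Sunday's, Thursday's, Tuesday's)

- what is said of single product includes crystals
- crystals is a solid; its amount is given per volume of the solution
- what was read earlier has a scatter of 0.5 percentage points, one standard deviation
- steps under discussion: reagent + single product -> double product + by-product; crystals <-> single product; starting material + reagent -> single product + by-product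

**Thursday's bracket.** Take Thursday's as the test, and assume the starting material converts at once, leaving c(reagent) at 0.600 M. You leave out the first minutes, when more reagent stands. Define the drain time as the time the straight loss needs to take the whole charge at that c(reagent): 173 min. The run is shorter than one drain time.

Hold c(reagent) at its top level and the floor is 53.8 %. Hold it at what the floor leaves, 0.323 M, and the ceiling is 75.1 %. In Thursday's, the reagent left falls in proportion to the single product. The drain time therefore acts as a lifetime, and your tightest figure is 63.0 %.

**The forecast.** It gives 65 %, 63 % and 9 %. Its ground is that “the single product is being consumed at its saturation level while crystals remain”. Its Thursday figure lies inside your bracket.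

**The flasks.** They give 64.6 %, 58.3 % and 8.25 %. Thursday's lies inside the bracket.

    reagent + single product → double product + by-product (k = 0.0270 M⁻¹ min⁻¹)
    crystals ⇌ single product, rate k2*(cs2 - [single product]) while solid is left; crystals form when [single product] > cs2 (solubility = 0.230 M, k = 1.60 min⁻¹)
    starting material + reagent → single product + by-product (k = 0.160 M⁻¹ min⁻¹)

**Falling reagent.** Thursday's still holds 20.2 % crystals at the end, so it is still draining. Part of why it keeps 58.3 % is the length of the run together with how little single product dissolves: run to 800 min, it stands at 7.59 %, and with the solubility limit taken away, it ends at 44.4 %. Over its second half, the drain time scaled to the mean simulated reagent gives a fall of 16 percentage points, and the flask fell 15 points. Sunday's, with 26.2 % crystals, ends with 2.68 % of its reagent: the same scaling gives 1.3 points of new double product, and the flask gained 1.2 points.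

(Readings and results were computed with constants of no real substance; the scatter is artificial.)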